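The benzene ring is unmasked from a 2-pyrone instead of being substituted. Its carbons bearing OH, the bridge CH2, OH, isobutyryl and OH are C2, C3, C4, C5 and C6 of a 5-isobutyryl-4-hydroxy-2-pyrone (ring A), and the prenylated carbon is the first CH2 of the 4-methylpent-3-enyl chain on C6. The precursor is therefore an isomer of the target, a bis(4-hydroxy-2-pyrone) joined through CH2 at both C3 atoms. In one operation Mg(OMe)2 cleaves the lactone C2–O1 bond of ring A and a Claisen closure between that chain CH2 and C2 builds the hexasubstituted carbocycle with all six substituents in place, while the ethyl methyl pyrone (ring B) stays intact.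

Key step: step 7

Remark: pyrones and phloroglucinol are drawn as single enol tautomers, silyl enol ether 2 is used as an E/Z mixture because its geometry is lost in step 2, and the diketone from 6-methylhept-5-en-2-one and methyl isobutyrate has a ten-carbon chain (C12H20O2), hence the name dec-8-ene-3,5-dione.

Step 1
Reactants: 1 pentan-3-one
Product: 2 3-(trimethylsilyloxy)pent-2-ene (E/Z mixture)
Conditions: LiN(i-Pr)2 (1.05 equiv), THF, −78 °C; Me3SiCl, −78 °C to rt; distillation
Reagents that add atoms: chlorotrimethylsilane, C[Si](C)(C)Cl
Why: Deprotonation of the symmetric ketone and O-silylation of the lithium enolate (silyl enol ether formation) raise no regiochemical question and give a nucleophile far more reactive towards acid chlorides than the ketone itself, which would let malonyl dichloride self-condense.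

Step 2
Reactants: 2 3-(trimethylsilyloxy)pent-2-ene, 3 malonyl dichloride
Product: 4 6-ethyl-4-hydroxy-5-methyl-2H-pyran-2-one (ring B pyrone)
Conditions: Et2O, −78 °C to rt, 16 h; precipitated product filtered, volatiles evaporated
Reagents that add atoms: none
Why: Silyl enol ether/malonyl dichloride pyrone annulation, in which C-acylation at the methyl-bearing enol carbon (loss of Me3SiCl) is followed by lactonization of the enol oxygen onto the second acid chloride and tautomerization, so the ethyl group ends at C6 and the methyl at C5.

Step 3
Reactants: 4 6-ethyl-4-hydroxy-5-methyl-2H-pyran-2-one, 5 Eschenmoser's salt (N,N-dimethylmethyleneiminium iodide)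
Product: 6 3-[(dimethylamino)methyl]-6-ethyl-4-hydroxy-5-methyl-2H-pyran-2-one
Conditions: 5 (1.1 equiv), MeCN, rt; then NaHCO3 (1 equiv), H2O
Reagents that add atoms: none
Why: Mannich reaction with a preformed iminium salt, in which C3 is the only free nucleophilic ring carbon (C5 and C6 are substituted) and the ammonium salt formed at room temperature does not eliminate, so the symmetric methylene-bis-pyrone should be avoided.

Step 4
Reactants: 7 6-methylhept-5-en-2-one, 8 methyl isobutyrate
Product: 9 2,9-dimethyldec-8-ene-3,5-dione
Conditions: NaH (2.2 equiv), 8 (2 equiv), THF, reflux, slow addition of 7; then 1 M HCl, 0 °C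
Reagents that add atoms: none
Why: Crossed Claisen condensation, in which the ester cannot self-condense productively (its own Claisen product has no acidic hydrogen), the ketone is acylated at the less hindered methyl group, and the second equivalent of hydride removes the product as its stable diketonate; the isolated alkene is inert.

Step 5
Reactants: 9 2,9-dimethyldec-8-ene-3,5-dione, 3 malonyl dichloride
Product: 10 4-hydroxy-5-(2-methylpropanoyl)-6-(4-methylpent-3-en-1-yl)-2H-pyran-2-one (ring A pyrone)
Conditions: 3 (1.1 equiv, slow addition), Et2O, 0 °C to 35 °C, continuous argon sparge; extraction into aq. NaHCO3, reacidification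
Reagents that add atoms: none
Why: 1,3-Diketone/malonyl dichloride pyrone annulation (C-acylation of the central carbon, then lactonization of an enol oxygen onto the remaining acid chloride), run in ether with constant removal of HCl because hydrochlorination of the trisubstituted alkene needs a high stationary HCl concentration; closure through the less hindered CH2-flanked enol is expected to dominate, and the regioisomer from the other enol oxygen would open to the same ester in step 7.

Step 6
Reactants: 6 3-[(dimethylamino)methyl]-6-ethyl-4-hydroxy-5-methyl-2H-pyran-2-one, 10 ring A pyrone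
Product: 12 3-[(6-ethyl-4-hydroxy-5-methyl-2-oxo-2H-pyran-3-yl)methyl]-4-hydroxy-5-(2-methylpropanoyl)-6-(4-methylpent-3-en-1-yl)-2H-pyran-2-one (bis-pyrone), via 6-ethyl-5-methyl-3-methylidenepyran-2,4-dione 11 (not isolated)
Conditions: 10 (1.5 equiv), 1,4-dioxane, 95 °C, slow addition of 6, argon stream; then 0.5 M HCl wash
Reagents that add atoms: none
Why: Thermal loss of dimethylamine from the Mannich base gives the electrophilic 3-methylidene dione (an ortho-quinone-methide analogue) and the enolic C3 of ring A, its only free nucleophilic carbon, adds in a Michael addition; excess 10 and a low stationary concentration of 11 should hold back the symmetric dimer of ring B.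

Step 7
Reactants: 12 bis-pyrone
Product: 14 3-{[2,4,6-trihydroxy-3-(3-methylbut-2-en-1-yl)-5-(2-methylpropanoyl)phenyl]methyl}-6-ethyl-4-hydroxy-5-methyl-2H-pyran-2-one (target), via ring-opened triacylmethane methyl ester 13 (not isolated)
Conditions: Mg(OMe)2 (8 equiv), dry degassed MeOH, reflux, argon; then cold 1 M HCl, 0 °C, EtOAc
Reagents that add atoms: none
Why: Methoxide from Mg(OMe)2 adds to the lactone carbonyl C2 of ring A and cleaves C2–O1 to the magnesium-chelated triacylmethane ester 13; because three acyl groups on one carbon cannot all lie in the chelate plane, the C6-derived carbonyl keeps ketone character, its alpha CH2 is enolized and attacks the ester carbon with loss of methoxide, and the trione formed tautomerizes to the benzene ring, which makes the sequence irreversible. The closest known reaction type is the magnesium alkoxide isomerization of acyl- and alkyl-substituted 4-hydroxy-2-pyrones and the corresponding polyketo esters into phloroglucinols (a biomimetic Claisen cyclization), and the closure itself is the classical delta-keto ester to cyclohexane-1,3-dione Dieckmann-type condensation. The one ring formed is closed 6-exo-trig by the bond between the chain CH2 and C2, the rest of the chain (CH2CH=CMe2) remains as the prenyl group, no stereocentre arises and the alkene is untouched. Two selectivities are required: ring A must open productively while ring B does not, and the chain CH2 must close instead of the isopropyl methine. The first should be secured by the 5-isobutyryl group, which makes C2 of ring A the carbonyl of a vinylogous acyl lactone and turns the opened form into a stabilized chelate with a free ester, whereas ring B is an electron-rich 4-oxidopyrone whose opened form would be a chelated diketonate with no ketone-like carbonyl next to its ethyl CH2 and can only close back. The second should be secured by the higher kinetic acidity and lower hindrance of the secondary CH2 and by the fact that only its closure aromatizes (a gem-dimethyl trione from the methine can revert by retro-Claisen opening); the 1,3,5-oxygen pattern and the positions of prenyl, isobutyryl and bridge follow from connectivity alone, since C2 and C4 flank C3 symmetrically.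

Compound list
1 | pentan-3-one | CCC(=O)CC | starting material
2 | 3-(trimethylsilyloxy)pent-2-ene (E/Z mixture) | CC=C(CC)O[Si](C)(C)C | intermediate
3 | malonyl dichloride | O=C(Cl)CC(=O)Cl | starting material
4 | 6-ethyl-4-hydroxy-5-methyl-2H-pyran-2-one (ring B pyrone) | CCc1oc(=O)cc(O)c1C | intermediate
5 | Eschenmoser's salt (N,N-dimethylmethyleneiminium iodide) | C=[N+](C)C.[I-] | starting material
6 | 3-[(dimethylamino)methyl]-6-ethyl-4-hydroxy-5-methyl-2H-pyran-2-one | CCc1oc(=O)c(CN(C)C)c(O)c1C | intermediate
7 | 6-methylhept-5-en-2-one | CC(=O)CCC=C(C)C | starting material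
8 | methyl isobutyrate (methyl 2-methylpropanoate) | COC(=O)C(C)C | starting material
9 | 2,9-dimethyldec-8-ene-3,5-dione | CC(C)C(=O)CC(=O)CCC=C(C)C | intermediate
10 | 4-hydroxy-5-(2-methylpropanoyl)-6-(4-methylpent-3-en-1-yl)-2H-pyran-2-one (ring A pyrone) | CC(C)C(=O)c1c(O)cc(=O)oc1CCC=C(C)C | intermediate
11 | 6-ethyl-5-methyl-3-methylidene-2H-pyran-2,4(3H)-dione (not isolated) | CCC1=C(C)C(=O)C(=C)C(=O)O1 | intermediate
12 | 3-[(6-ethyl-4-hydroxy-5-methyl-2-oxo-2H-pyran-3-yl)methyl]-4-hydroxy-5-(2-methylpropanoyl)-6-(4-methylpent-3-en-1-yl)-2H-pyran-2-one (bis-pyrone) | CCc1oc(=O)c(Cc2c(O)c(C(=O)C(C)C)c(CCC=C(C)C)oc2=O)c(O)c1C | intermediate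
13 | methyl 2-[(6-ethyl-4-hydroxy-5-methyl-2-oxo-2H-pyran-3-yl)methyl]-9-methyl-4-(2-methylpropanoyl)-3,5-dioxodec-8-enoate (magnesium chelate in the flask, not isolated) | COC(=O)C(Cc1c(O)c(C)c(CC)oc1=O)C(=O)C(C(=O)C(C)C)C(=O)CCC=C(C)C | intermediate
14 | 3-{[2,4,6-trihydroxy-3-(3-methylbut-2-en-1-yl)-5-(2-methylpropanoyl)phenyl]methyl}-6-ethyl-4-hydroxy-5-methyl-2H-pyran-2-one (no stereocentres, alkene with two identical methyl groups) | CCc1oc(=O)c(Cc2c(O)c(CC=C(C)C)c(O)c(C(=O)C(C)C)c2O)c(O)c1C | target

Total step count: 7. Longest linear sequence: 5 steps (steps 1, 2, 3, 6, 7 from pentan-3-one); the ring A branch (steps 4, 5, 6, 7) is 4 steps.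

Steps most likely to fail

Step 7. The opened triacylmethane may fragment by retro-Claisen loss of an acyl group before the carbocycle closes. Ring B may also open and reclose, closure may run through the isopropyl methine, the methylene bridge may scramble by retro-Michael cleavage, or the prenyl group may cyclize onto a neighbouring OH during the acidic quench. The fallback gives up the pyrone-to-arene isomerization and builds the arene by classical substitution; it sets out from Mannich base 6 and comes back at target 14. Phloroglucinol would be C-acylated with isobutyryl chloride (AlCl3, PhNO2/CH2Cl2, Friedel–Crafts acylation) to 2-methyl-1-(2,4,6-trihydroxyphenyl)propan-1-one F1. This would be mono-C-prenylated with prenyl bromide (DBU, THF, rt) to 2-methyl-1-[2,4,6-trihydroxy-3-(3-methylbut-2-en-1-yl)phenyl]propan-1-one F2. Heating F2 with 6 in dioxane would alkylate its single free ring position through methylidene dione 11 and give 14.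

Step 5. HCl may add across the trisubstituted alkene, the acid chloride may self-condense, or the lactone may close mainly through the other enol oxygen. The fallback avoids free HCl; it sets out from diketone 9 and comes back at pyrone 10. Soft-enolization C-acylation of 9 with methyl 3-chloro-3-oxopropanoate (MgCl2, pyridine, CH2Cl2, 0 °C) would give methyl 9-methyl-4-(2-methylpropanoyl)-3,5-dioxodec-8-enoate F3. Lactonization of F3 with loss of methanol (DBU, toluene, reflux) would then give 10.

Step 6. Retro-Mannich cleavage may release ring B pyrone, which then captures the methylidene dione to give the symmetric dimer, and the electron-poor ring A pyrone may add sluggishly. The fallback inverts the roles of the two partners, so that the weaker nucleophile carries the leaving group; it sets out from pyrone 10 (with pyrone 4 and salt 5) and comes back at bis-pyrone 12. Aminomethylation of 10 with 5 (MeCN, rt) would give 3-[(dimethylamino)methyl]-4-hydroxy-5-(2-methylpropanoyl)-6-(4-methylpent-3-en-1-yl)-2H-pyran-2-one F4. Heating F4 with excess 4 in dioxane would generate 3-methylidene-5-(2-methylpropanoyl)-6-(4-methylpent-3-en-1-yl)-2H-pyran-2,4(3H)-dione F5, which the more nucleophilic C3 of 4 would trap to give 12.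

Further compounds
F1 | step 7 | 2-methyl-1-(2,4,6-trihydroxyphenyl)propan-1-one | CC(C)C(=O)c1c(O)cc(O)cc1O
F2 | step 7 | 2-methyl-1-[2,4,6-trihydroxy-3-(3-methylbut-2-en-1-yl)phenyl]propan-1-one | CC(C)C(=O)c1c(O)cc(O)c(CC=C(C)C)c1O
F3 | step 5 | methyl 9-methyl-4-(2-methylpropanoyl)-3,5-dioxodec-8-enoate | COC(=O)CC(=O)C(C(=O)C(C)C)C(=O)CCC=C(C)C
F4 | step 6 | 3-[(dimethylamino)methyl]-4-hydroxy-5-(2-methylpropanoyl)-6-(4-methylpent-3-en-1-yl)-2H-pyran-2-one | CC(C)C(=O)c1c(O)c(CN(C)C)c(=O)oc1CCC=C(C)C
F5 | step 6 | 3-methylidene-5-(2-methylpropanoyl)-6-(4-methylpent-3-en-1-yl)-2H-pyran-2,4(3H)-dione | CC(C)C(=O)C1=C(CCC=C(C)C)OC(=O)C(=C)C1=O
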